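**Retrosynthetic overview**
1. The target is a trans-fused decalin in which ring B carries oxygen at C8, next to C9 and two bonds from the ring-fusion carbon C10, and the shared quaternary carbon C5 carries the C14 methyl. The plan rests on reading the C8 oxygen as the enol ether oxygen of a 2-silyloxydiene C7=C8–C9=C10 and C14 as a formyl group on a C5=C6 dienophile tied to C10 through C4–C3–C2–C1.
2. Endgame disconnections: both (Z)-hex-2-enoates from hex-2-ynoates at O3 and O9; C8–OH from the 8-ketone; the C7 isopropenyl group by α-alkenylation of that ketone; C9–O by Rubottom oxidation of the C8=C9 silyl enol ether; the C14 methyl from the angular formyl group.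
3. Key disconnection: C5–C10 and C6–C7 by an intramolecular Diels–Alder reaction of an acyclic silyloxytrienal; rings A and B are formed together and C5 and C10 are set.
4. The trienal is built linearly from (Z)-hept-4-enal: syn-crotylboration (C3, C4), hydroboration of the new vinyl group, cross-metathesis with methyl vinyl ketone, oxidation, α-methylenation with formaldehyde, enol silylation.

Key step: step 8

Remark: eremophilane numbering is used for all bicyclic compounds (ring A: C1–C5 and C10; ring B: C5–C10; C14 on C5, C15 on C4, C11–C13 the isopropenyl group; β is the face of the C5 substituent, α that of H-10). The 1-ethoxyethyl group is carried as a mixture of two epimers at its acetal carbon and is removed in the last step.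

Step 1
Reactants: 1 (Z)-hept-4-enal; 2 (Z)-but-2-ene
Product: 4 (3R,4R,7Z)-3-methyldeca-1,7-dien-4-ol, via diisopinocampheylborinate 3 (not isolated)
Conditions: 2, KOt-Bu, n-BuLi, THF, −78 → −45 °C; (−)-Ipc2BOMe [from (+)-α-pinene], −78 °C; BF3·OEt2; 1, −78 °C; NaOH, H2O2, 0 °C → rt
Reagents that add atoms: (Z)-but-2-ene (2), C/C=C\C
Why: Brown asymmetric crotylboration through a closed chair-like six-membered transition state, in which the Z-crotyl geometry should give the 3,4-syn relationship and the isopinocampheyl groups derived from (+)-α-pinene should direct attack to the Si face of the aldehyde, setting both new stereocentres as R; the remote Z-alkene is a spectator.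

Step 2
Reactants: 4 (3R,4R,7Z)-3-methyldeca-1,7-dien-4-ol
Product: 5 tert-butyl(dimethyl){[(3R,4R,7Z)-3-methyldeca-1,7-dien-4-yl]oxy}silane
Conditions: t-BuMe2SiOTf, 2,6-lutidine, CH2Cl2, −78 → 0 °C
Reagents that add atoms: tert-butyldimethylsilyl trifluoromethanesulfonate, CC(C)(C)[Si](C)(C)OS(=O)(=O)C(F)(F)F
Why: Silylation of the secondary alcohol with a silyl triflate and a hindered pyridine base gives an ether that should survive every step up to the fluoride cleavage in step 17.

Step 3
Reactants: 5 tert-butyl(dimethyl){[(3R,4R,7Z)-3-methyldeca-1,7-dien-4-yl]oxy}silane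
Product: 7 (3R,4R,7Z)-4-[(tert-butyldimethylsilyl)oxy]-3-methyldec-7-en-1-ol, via alkyl-9-BBN borane 6 (not isolated)
Conditions: 9-BBN, THF, 0 °C → rt; NaOH, H2O2, 0 °C
Reagents that add atoms: hydrogen peroxide, OO
Why: Hydroboration–oxidation with 9-BBN adds anti-Markovnikov and far faster to the monosubstituted vinyl group than to the internal 1,2-disubstituted alkene, so only the terminal alkene should become the primary alcohol and no stereocentre is touched.

Step 4
Reactants: 7 (3R,4R,7Z)-4-[(tert-butyldimethylsilyl)oxy]-3-methyldec-7-en-1-ol; 8 but-3-en-2-one (methyl vinyl ketone)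
Product: 9 (3E,7R,8R)-7-[(tert-butyldimethylsilyl)oxy]-10-hydroxy-8-methyldec-3-en-2-one
Conditions: 8 (excess), second-generation Grubbs catalyst RuCl2(=CHPh)(H2IMes)(PCy3) (5 mol%), CH2Cl2, 40 °C
Reagents that add atoms: but-3-en-2-one (8), C=CC(C)=O
Why: Olefin cross-metathesis exchanges the propylidene end of the internal alkene for the acylmethylidene of the electron-poor enone, which is slow to homodimerise, and should give the E-enone; 7 has no second alkene, so ring-closing metathesis cannot compete.

Step 5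
Reactants: 9 (3E,7R,8R)-7-[(tert-butyldimethylsilyl)oxy]-10-hydroxy-8-methyldec-3-en-2-one
Product: 10 (3R,4R,7E)-4-[(tert-butyldimethylsilyl)oxy]-3-methyl-9-oxodec-7-enal
Conditions: Dess–Martin periodinane, CH2Cl2, 0 °C → rt
Reagents that add atoms: none
Why: Dess–Martin oxidation takes the primary alcohol to the aldehyde under near-neutral conditions that should leave the enone and the silyl ether untouched.

Step 6
Reactants: 10 (3R,4R,7E)-4-[(tert-butyldimethylsilyl)oxy]-3-methyl-9-oxodec-7-enal; 11 formaldehyde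
Product: 12 (3R,4R,7E)-4-[(tert-butyldimethylsilyl)oxy]-3-methyl-2-methylidene-9-oxodec-7-enal
Conditions: 11 (37% aq.), pyrrolidine (10 mol%), EtCO2H (10 mol%), i-PrOH, 45 °C
Reagents that add atoms: formaldehyde (11), C=O
Why: Amine-catalysed α-methylenation (Mannich condensation, then β-elimination of the amine), in which the aldehyde enamine should attack the methyleneiminium ion far faster than the much less electrophilic tethered enone, while the methyl ketone is not engaged and the neighbouring stereocentre carries no acidifying group.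

Step 7
Reactants: 12 (3R,4R,7E)-4-[(tert-butyldimethylsilyl)oxy]-3-methyl-2-methylidene-9-oxodec-7-enal
Product: 13 (3R,4R,7E)-4-[(tert-butyldimethylsilyl)oxy]-3-methyl-2-methylidene-9-[(triisopropylsilyl)oxy]deca-7,9-dienal
Conditions: i-Pr3SiOTf, Et3N, CH2Cl2, −78 → 0 °C
Reagents that add atoms: triisopropylsilyl trifluoromethanesulfonate, CC(C)[Si](C(C)C)(C(C)C)OS(=O)(=O)C(F)(F)F
Why: Soft enolisation of the methyl ketone (silyl triflate and tertiary amine) should give the cross-conjugated 2-silyloxydiene by kinetic loss of a methyl proton, while the 2-substituted acrolein has no enolisable α-hydrogen and should stay as it is.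

Step 8
Reactants: 13 (3R,4R,7E)-4-[(tert-butyldimethylsilyl)oxy]-3-methyl-2-methylidene-9-[(triisopropylsilyl)oxy]deca-7,9-dienal
Product: 14 (3R,4R,5R,10S)-3α-[(tert-butyldimethylsilyl)oxy]-8-[(triisopropylsilyl)oxy]-11,12,13-trinoreremophil-8-en-14-al (trans-fused octalin; 4β-CH3; 5β-CHO; 10α-H; silyl enol ether C8=C9)
Conditions: toluene (0.01 M), BHT (trace), 110 °C, sealed tube, base-washed glass
Reagents that add atoms: none
Why: A thermal, concerted but asynchronous normal-electron-demand [4+2] cycloaddition in which the HOMO of the 2-silyloxydiene (largest coefficient at C7) meets the LUMO of the 2-substituted acrolein (largest coefficient at C6), so that C6–C7 bonding leads and C5–C10 follows. The closest known reaction type is the intramolecular Diels–Alder reaction of 1,7,9-decatrienes whose dienophile is an α-substituted acrolein, which gives decalins with an angular formyl group. Ring B is the cycloadduct ring, closed by both new bonds (C5–C10 and C6–C7), and ring A is the tether ring, closed in the same event by C5–C10 across the C1–C4 chain, each as a six-membered ring. C5 and C10 are the new stereocentres: their trans relationship should follow from the transition state with the formyl group endo over the diene and the tether exo, and their absolute sense from the chair-like folding of the tether that keeps the C4 methyl and the C3 silyloxy group equatorial and avoids allylic strain between C4 and the C5=C6 unit. The step needs trans ring fusion and one dienophile face; the endo preference of the formyl group and the C3/C4 stereocentres set in step 1 are relied on for these, as an expectation from close analogues and not a certainty. The silyl enol ether left in the product fixes the C8 oxygen and marks C9 for oxidation.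

Step 9
Reactants: 14 (3R,4R,5R,10S)-3α-[(tert-butyldimethylsilyl)oxy]-8-[(triisopropylsilyl)oxy]-11,12,13-trinoreremophil-8-en-14-al
Product: 15 (3R,4R,5R,10S)-3α-[(tert-butyldimethylsilyl)oxy]-8-[(triisopropylsilyl)oxy]-11,12,13-trinoreremophil-8-en-14-ol
Conditions: NaBH4, THF/MeOH, 0 °C
Reagents that add atoms: none
Why: Borohydride reduction of the neopentyl aldehyde gives the primary alcohol, and the basic medium should keep intact the triisopropylsilyl enol ether that masks the C8 ketone.

Step 10
Reactants: 15 (3R,4R,5R,10S)-3α-[(tert-butyldimethylsilyl)oxy]-8-[(triisopropylsilyl)oxy]-11,12,13-trinoreremophil-8-en-14-ol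
Product: 17 O-[(3R,4R,5R,10S)-3α-(tert-butyldimethylsilyloxy)-8-(triisopropylsilyloxy)-11,12,13-trinoreremophil-8-en-14-yl] S-methyl dithiocarbonate, via sodium xanthate 16 (not isolated)
Conditions: NaH, THF, 0 °C → rt; CS2; MeI
Reagents that add atoms: carbon disulfide, S=C=S; iodomethane, CI
Why: Xanthate formation (alkoxide addition to CS2, then S-methylation) is the first stage of a Barton–McCombie deoxygenation and should be tolerated by both silyl ethers and the silyl enol ether.

Step 11
Reactants: 17 O-[(3R,4R,5R,10S)-3α-(tert-butyldimethylsilyloxy)-8-(triisopropylsilyloxy)-11,12,13-trinoreremophil-8-en-14-yl] S-methyl dithiocarbonate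
Product: 18 (3R,4R,5S,10S)-3α-[(tert-butyldimethylsilyl)oxy]-8-[(triisopropylsilyl)oxy]-11,12,13-trinoreremophil-8-ene (C14 is now the angular methyl)
Conditions: Bu3SnH, AIBN, toluene, 110 °C, slow addition
Reagents that add atoms: none
Why: Barton–McCombie deoxygenation, in which the stannyl radical adds to the thiocarbonyl sulfur, β-scission releases the primary C14 radical and the tin hydride reduces it to the methyl group; the quaternary C5 offers no β-hydrogen for a Chugaev elimination and cyclisation of the radical onto the enol ether would need a four-membered or strained bridged ring.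

Step 12
Reactants: 18 (3R,4R,5S,10S)-3α-[(tert-butyldimethylsilyl)oxy]-8-[(triisopropylsilyl)oxy]-11,12,13-trinoreremophil-8-ene
Product: 20 (3R,4R,5R,9S,10R)-3α-[(tert-butyldimethylsilyl)oxy]-9α-[(triisopropylsilyl)oxy]-11,12,13-trinoreremophilan-8-one, via silyloxy epoxide 19 (not isolated)
Conditions: mCPBA, NaHCO3, CH2Cl2, −20 → 0 °C
Reagents that add atoms: 3-chloroperoxybenzoic acid, OOC(=O)c1cccc(Cl)c1
Why: Rubottom oxidation, in which the peracid should epoxidise the electron-rich enol ether from the α face (anti to the axial C5 methyl, which is syn-axial to the β side of C9) and the silyloxy epoxide opens with 1,4-silyl shift to the 9α-silyloxy 8-ketone, setting C9 with its oxygen equatorial.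

Step 13
Reactants: 20 (3R,4R,5R,9S,10R)-3α-[(tert-butyldimethylsilyl)oxy]-9α-[(triisopropylsilyl)oxy]-11,12,13-trinoreremophilan-8-one
Product: 21 (3R,4R,5R,9S,10R)-3α-[(tert-butyldimethylsilyl)oxy]-9α-[(triisopropylsilyl)oxy]-8-[(trimethylsilyl)oxy]-11,12,13-trinoreremophil-7-ene
Conditions: LiN(i-Pr)2, Me3SiCl, THF, −78 °C; non-aqueous work-up
Reagents that add atoms: chlorotrimethylsilane, C[Si](C)(C)Cl
Why: Kinetic enolate formation and O-silylation, in which the hindered amide base should take a proton from the unsubstituted C7 methylene and not the tertiary C9–H shielded by the triisopropylsilyloxy group, fixing the enol ether at C7=C8.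

Step 14
Reactants: 21 (3R,4R,5R,9S,10R)-3α-[(tert-butyldimethylsilyl)oxy]-9α-[(triisopropylsilyl)oxy]-8-[(trimethylsilyl)oxy]-11,12,13-trinoreremophil-7-ene; 22 2-bromopropene
Product: 24 (3R,4R,5R,7S,9S,10R)-3α-[(tert-butyldimethylsilyl)oxy]-9α-[(triisopropylsilyl)oxy]eremophil-11-en-8-one (7α-isopropenyl), via tributyltin enolate 23 (not isolated)
Conditions: 22 (excess), Bu3SnF, Pd2(dba)3 (cat.), P(t-Bu)3 (cat.), toluene, 85 °C, sealed tube
Reagents that add atoms: 2-bromopropene (22), CC(Br)=C
Why: Palladium-catalysed α-alkenylation of a ketone enolate (fluoride-driven Si-to-Sn exchange gives the tin enolate, which transmetalates to the alkenylpalladium bromide formed by oxidative addition of 22 to zerovalent palladium, and reductive elimination forms C7–C11), in which the metal is expected on the less hindered α face of C7, anti to the C5 methyl, so that the isopropenyl group should enter equatorial (7S), and the neutral medium should keep the β,γ-unsaturated ketone from enolising toward the conjugated isomer.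

Step 15
Reactants: 24 (3R,4R,5R,7S,9S,10R)-3α-[(tert-butyldimethylsilyl)oxy]-9α-[(triisopropylsilyl)oxy]eremophil-11-en-8-one
Product: 25 (3R,4R,5R,7S,8R,9S,10R)-3α-[(tert-butyldimethylsilyl)oxy]-9α-[(triisopropylsilyl)oxy]eremophil-11-en-8α-ol
Conditions: LiBH(s-Bu)3, THF, −78 °C; NaOH, H2O2, 0 °C
Reagents that add atoms: none
Why: Reduction with a bulky trialkylborohydride, which attacks a cyclohexanone along the equatorial direction, should place the new hydroxyl axial on the α face (8R), cis to the C9 oxygen and to the isopropenyl group.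

Step 16
Reactants: 25 (3R,4R,5R,7S,8R,9S,10R)-3α-[(tert-butyldimethylsilyl)oxy]-9α-[(triisopropylsilyl)oxy]eremophil-11-en-8α-ol
Product: 26 (3R,4R,5R,7S,8R,9S,10R)-3α-[(tert-butyldimethylsilyl)oxy]-8α-(1-ethoxyethoxy)-9α-[(triisopropylsilyl)oxy]eremophil-11-ene
Conditions: ethyl vinyl ether, PPTS (cat.), CH2Cl2, rt
Reagents that add atoms: ethyl vinyl ether, C=COCC
Why: Acid-catalysed addition of the alcohol to a vinyl ether (acetal protection) masks the axial C8 hydroxyl so that only O3 and O9 are acylated later; the small oxocarbenium electrophile should reach the flanked hydroxyl and the weak acid should spare the isopropenyl group and the silyl ethers.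

Step 17
Reactants: 26 (3R,4R,5R,7S,8R,9S,10R)-3α-[(tert-butyldimethylsilyl)oxy]-8α-(1-ethoxyethoxy)-9α-[(triisopropylsilyl)oxy]eremophil-11-ene
Product: 27 (3R,4R,5R,7S,8R,9S,10R)-8α-(1-ethoxyethoxy)eremophil-11-ene-3α,9α-diol
Conditions: Bu4NF, THF, rt
Reagents that add atoms: none
Why: Fluoride cleavage of both silyl ethers, driven by Si–F bond formation, should leave the base-stable acetal at O8 in place, and no acyl group is yet present that could migrate.

Step 18
Reactants: 27 (3R,4R,5R,7S,8R,9S,10R)-8α-(1-ethoxyethoxy)eremophil-11-ene-3α,9α-diol; 28 hex-2-ynoic acid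
Product: 29 (3R,4R,5R,7S,8R,9S,10R)-8α-(1-ethoxyethoxy)eremophil-11-ene-3α,9α-diyl bis(hex-2-ynoate)
Conditions: 28 (excess), DCC, DMAP (cat.), CH2Cl2, 0 °C → rt
Reagents that add atoms: hex-2-ynoic acid (28), CCCC#CC(=O)O
Why: Steglich esterification (carbodiimide activation, DMAP acyl transfer) should acylate the two equatorial secondary alcohols at C3 and C9, the alkynoate serving as a configurationally safe precursor of the Z-alkenoate.

Step 19
Reactants: 29 (3R,4R,5R,7S,8R,9S,10R)-8α-(1-ethoxyethoxy)eremophil-11-ene-3α,9α-diyl bis(hex-2-ynoate)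
Product: 30 (3R,4R,5R,7S,8R,9S,10R)-8α-(1-ethoxyethoxy)eremophil-11-ene-3α,9α-diyl bis[(2Z)-hex-2-enoate]
Conditions: H2 (1 atm), Pd/CaCO3 poisoned with Pb(OAc)2 (Lindlar catalyst), quinoline, EtOAc, rt
Reagents that add atoms: none
Why: Lindlar semihydrogenation adds one equivalent of hydrogen syn to each alkyne on the poisoned palladium surface and should give the two (Z)-hex-2-enoates, the 1,1-disubstituted isopropenyl alkene and the product alkenes being reduced much more slowly.

Step 20
Reactants: 30 (3R,4R,5R,7S,8R,9S,10R)-8α-(1-ethoxyethoxy)eremophil-11-ene-3α,9α-diyl bis[(2Z)-hex-2-enoate]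
Product: 31 (3R,4R,5R,7S,8R,9S,10R)-8α-hydroxyeremophil-11-ene-3α,9α-diyl bis[(2Z)-hex-2-enoate] (CNP0420276.1)
Conditions: PPTS (cat.), MeOH, rt
Reagents that add atoms: none
Why: Mild acid-catalysed transacetalisation to methanol should remove the 1-ethoxyethyl group and free the C8 hydroxyl without base-promoted acyl migration and without touching the Z-enoates or the isopropenyl group.

**Compound list**
1 | (Z)-hept-4-enal | CC/C=C\CCC=O | starting material
2 | (Z)-but-2-ene | C/C=C\C | starting material
3 | (3R,4R,7Z)-3-methyldeca-1,7-dien-4-yl bis(isopinocampheyl)borinate [isopinocampheyl from (+)-α-pinene] | C=C[C@@H](C)[C@H](OB([C@@H]1C[C@@H]2C[C@H]([C@H]1C)C2(C)C)[C@@H]1C[C@@H]2C[C@H]([C@H]1C)C2(C)C)CC/C=C\CC | intermediate (not isolated)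
4 | (3R,4R,7Z)-3-methyldeca-1,7-dien-4-ol | C=C[C@@H](C)[C@H](O)CC/C=C\CC | intermediate
5 | tert-butyl(dimethyl){[(3R,4R,7Z)-3-methyldeca-1,7-dien-4-yl]oxy}silane | C=C[C@@H](C)[C@H](O[Si](C)(C)C(C)(C)C)CC/C=C\CC | intermediate
6 | 9-[(3R,4R,7Z)-4-(tert-butyldimethylsilyloxy)-3-methyldec-7-en-1-yl]-9-borabicyclo[3.3.1]nonane | B1(C2CCCC1CCC2)CC[C@@H](C)[C@H](O[Si](C)(C)C(C)(C)C)CC/C=C\CC | intermediate (not isolated)
7 | (3R,4R,7Z)-4-[(tert-butyldimethylsilyl)oxy]-3-methyldec-7-en-1-ol | OCC[C@@H](C)[C@H](O[Si](C)(C)C(C)(C)C)CC/C=C\CC | intermediate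
8 | but-3-en-2-one (methyl vinyl ketone) | C=CC(C)=O | starting material
9 | (3E,7R,8R)-7-[(tert-butyldimethylsilyl)oxy]-10-hydroxy-8-methyldec-3-en-2-one | OCC[C@@H](C)[C@H](O[Si](C)(C)C(C)(C)C)CC/C=C/C(C)=O | intermediate
10 | (3R,4R,7E)-4-[(tert-butyldimethylsilyl)oxy]-3-methyl-9-oxodec-7-enal | O=CC[C@@H](C)[C@H](O[Si](C)(C)C(C)(C)C)CC/C=C/C(C)=O | intermediate
11 | formaldehyde | C=O | starting material
12 | (3R,4R,7E)-4-[(tert-butyldimethylsilyl)oxy]-3-methyl-2-methylidene-9-oxodec-7-enal | C=C(C=O)[C@@H](C)[C@H](O[Si](C)(C)C(C)(C)C)CC/C=C/C(C)=O | intermediate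
13 | (3R,4R,7E)-4-[(tert-butyldimethylsilyl)oxy]-3-methyl-2-methylidene-9-[(triisopropylsilyl)oxy]deca-7,9-dienal (key-step precursor) | C=C(C=O)[C@@H](C)[C@H](O[Si](C)(C)C(C)(C)C)CC/C=C/C(O[Si](C(C)C)(C(C)C)C(C)C)=C | intermediate
14 | (3R,4R,5R,10S)-3α-[(tert-butyldimethylsilyl)oxy]-8-[(triisopropylsilyl)oxy]-11,12,13-trinoreremophil-8-en-14-al (key-step product) | C1C[C@]2(C=O)[C@@H](C)[C@H](O[Si](C)(C)C(C)(C)C)CC[C@H]2C=C1O[Si](C(C)C)(C(C)C)C(C)C | intermediate
15 | (3R,4R,5R,10S)-3α-[(tert-butyldimethylsilyl)oxy]-8-[(triisopropylsilyl)oxy]-11,12,13-trinoreremophil-8-en-14-ol | C1C[C@]2(CO)[C@@H](C)[C@H](O[Si](C)(C)C(C)(C)C)CC[C@H]2C=C1O[Si](C(C)C)(C(C)C)C(C)C | intermediate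
16 | sodium xanthate of 15 (sodium O-alkyl dithiocarbonate at O14) | C1C[C@]2(COC(=S)[S-])[C@@H](C)[C@H](O[Si](C)(C)C(C)(C)C)CC[C@H]2C=C1O[Si](C(C)C)(C(C)C)C(C)C.[Na+] | intermediate (not isolated)
17 | O-[(3R,4R,5R,10S)-3α-(tert-butyldimethylsilyloxy)-8-(triisopropylsilyloxy)-11,12,13-trinoreremophil-8-en-14-yl] S-methyl dithiocarbonate | C1C[C@]2(COC(=S)SC)[C@@H](C)[C@H](O[Si](C)(C)C(C)(C)C)CC[C@H]2C=C1O[Si](C(C)C)(C(C)C)C(C)C | intermediate
18 | (3R,4R,5S,10S)-3α-[(tert-butyldimethylsilyl)oxy]-8-[(triisopropylsilyl)oxy]-11,12,13-trinoreremophil-8-ene | C1C[C@]2(C)[C@@H](C)[C@H](O[Si](C)(C)C(C)(C)C)CC[C@H]2C=C1O[Si](C(C)C)(C(C)C)C(C)C | intermediate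
19 | 8α,9α-epoxide of 18 (8β-triisopropylsilyloxy) | C1C[C@]2(C)[C@@H](C)[C@H](O[Si](C)(C)C(C)(C)C)CC[C@H]2[C@@H]3O[C@]13O[Si](C(C)C)(C(C)C)C(C)C | intermediate (not isolated)
20 | (3R,4R,5R,9S,10R)-3α-[(tert-butyldimethylsilyl)oxy]-9α-[(triisopropylsilyl)oxy]-11,12,13-trinoreremophilan-8-one | C1C[C@]2(C)[C@@H](C)[C@H](O[Si](C)(C)C(C)(C)C)CC[C@H]2[C@H](O[Si](C(C)C)(C(C)C)C(C)C)C1=O | intermediate
21 | (3R,4R,5R,9S,10R)-3α-[(tert-butyldimethylsilyl)oxy]-9α-[(triisopropylsilyl)oxy]-8-[(trimethylsilyl)oxy]-11,12,13-trinoreremophil-7-ene | C=1C[C@]2(C)[C@@H](C)[C@H](O[Si](C)(C)C(C)(C)C)CC[C@H]2[C@H](O[Si](C(C)C)(C(C)C)C(C)C)C=1O[Si](C)(C)C | intermediate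
22 | 2-bromopropene | CC(Br)=C | starting material
23 | tributyltin enolate corresponding to 21 (O-stannyl form) | C=1C[C@]2(C)[C@@H](C)[C@H](O[Si](C)(C)C(C)(C)C)CC[C@H]2[C@H](O[Si](C(C)C)(C(C)C)C(C)C)C=1O[Sn](CCCC)(CCCC)CCCC | intermediate (not isolated)
24 | (3R,4R,5R,7S,9S,10R)-3α-[(tert-butyldimethylsilyl)oxy]-9α-[(triisopropylsilyl)oxy]eremophil-11-en-8-one | C=C(C)[C@@H]1C[C@]2(C)[C@@H](C)[C@H](O[Si](C)(C)C(C)(C)C)CC[C@H]2[C@H](O[Si](C(C)C)(C(C)C)C(C)C)C1=O | intermediate
25 | (3R,4R,5R,7S,8R,9S,10R)-3α-[(tert-butyldimethylsilyl)oxy]-9α-[(triisopropylsilyl)oxy]eremophil-11-en-8α-ol | C=C(C)[C@@H]1C[C@]2(C)[C@@H](C)[C@H](O[Si](C)(C)C(C)(C)C)CC[C@H]2[C@H](O[Si](C(C)C)(C(C)C)C(C)C)[C@@H]1O | intermediate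
26 | (3R,4R,5R,7S,8R,9S,10R)-3α-[(tert-butyldimethylsilyl)oxy]-8α-(1-ethoxyethoxy)-9α-[(triisopropylsilyl)oxy]eremophil-11-ene | C=C(C)[C@@H]1C[C@]2(C)[C@@H](C)[C@H](O[Si](C)(C)C(C)(C)C)CC[C@H]2[C@H](O[Si](C(C)C)(C(C)C)C(C)C)[C@@H]1OC(C)OCC | intermediate
27 | (3R,4R,5R,7S,8R,9S,10R)-8α-(1-ethoxyethoxy)eremophil-11-ene-3α,9α-diol | C=C(C)[C@@H]1C[C@]2(C)[C@@H](C)[C@H](O)CC[C@H]2[C@H](O)[C@@H]1OC(C)OCC | intermediate
28 | hex-2-ynoic acid | CCCC#CC(=O)O | starting material
29 | (3R,4R,5R,7S,8R,9S,10R)-8α-(1-ethoxyethoxy)eremophil-11-ene-3α,9α-diyl bis(hex-2-ynoate) | C=C(C)[C@@H]1C[C@]2(C)[C@@H](C)[C@H](OC(=O)C#CCCC)CC[C@H]2[C@H](OC(=O)C#CCCC)[C@@H]1OC(C)OCC | intermediate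
30 | (3R,4R,5R,7S,8R,9S,10R)-8α-(1-ethoxyethoxy)eremophil-11-ene-3α,9α-diyl bis[(2Z)-hex-2-enoate] | C=C(C)[C@@H]1C[C@]2(C)[C@@H](C)[C@H](OC(=O)/C=C\CCC)CC[C@H]2[C@H](OC(=O)/C=C\CCC)[C@@H]1OC(C)OCC | intermediate
31 | (3R,4R,5R,7S,8R,9S,10R)-8α-hydroxyeremophil-11-ene-3α,9α-diyl bis[(2Z)-hex-2-enoate] (CNP0420276.1) | C=C(C)[C@@H]1C[C@]2(C)[C@@H](C)[C@H](OC(=O)/C=C\CCC)CC[C@H]2[C@H](OC(=O)/C=C\CCC)[C@@H]1O | target

**Total step count:** 20
**Longest linear sequence:** 20 steps (1 to 31; the route is fully linear)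

**Three steps most likely to fail**

Step 14 (C7 isopropenylation). What may go wrong is β-hydride elimination from the palladium enolate (dehydrogenation toward the 6-en-8-one), failure of the hindered secondary enolate to transmetalate, or drift of the new double bond into conjugation with loss of the C7 configuration. The fallback sets out from 20 and comes back at 26. The lithium enolate of 20 (LiN(i-Pr)2, THF, −78 °C, then ZnCl2) is added to acetone in an aldol reaction to give the 7α-(2-hydroxypropan-2-yl) 8-ketone F1, the new C–C bond forming on the α face. LiBH(s-Bu)3 should then reduce the ketone from the equatorial direction to give the 8α,11-diol F2. Ethyl vinyl ether and PPTS should protect the secondary hydroxyl ahead of the more hindered tertiary one and give the 8α-(1-ethoxyethyl) ether F3. The Burgess reagent (benzene, 50 °C) dehydrates the tertiary alcohol by syn-elimination, expected mainly toward a methyl group because the alternative tetrasubstituted alkene is strained against C6 and O8, and gives 26.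

Step 8 (key cycloaddition). What may go wrong is a weak endo preference of the formyl group, so that the cis-fused adduct forms beside the trans-fused one. The fallback sets out from 18, taken as the mixture of ring-fusion isomers carried through steps 9 to 11, and comes back at 18. Saegusa–Ito oxidation (Pd(OAc)2, MeCN, rt) converts both isomers into the same 9-en-8-one F4, in which C10 is trigonal. Dissolving-metal reduction (Li, liquid NH3, THF, t-BuOH, −78 °C) should protonate C10 axially, as is usual for octalones with an angular methyl, and give the trans-fused lithium enolate. Trapping on oxygen with i-Pr3SiOTf returns 18 with the trans ring fusion.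

Step 11 (deoxygenation at C14). What may go wrong is slow β-scission of the radical adduct of the primary neopentyl xanthate, so that the alcohol is regenerated or the thiocarbonyl group is merely reduced. The fallback sets out from 14 and comes back at 18. Condensation of 14 with TsNHNH2 (THF, rt) gives the C14 tosylhydrazone F5. Catecholborane (CHCl3, 0 °C) adds hydride to the C=N bond, and NaOAc·3H2O at reflux triggers loss of sulfinate and of dinitrogen from the resulting diazene, which turns the formyl carbon directly into the C14 methyl group of 18.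

**Further compounds**
F1 | step 14 | (3R,4R,5R,7S,9S,10R)-3α-[(tert-butyldimethylsilyl)oxy]-11-hydroxy-9α-[(triisopropylsilyl)oxy]eremophilan-8-one | CC(C)(O)[C@@H]1C[C@]2(C)[C@@H](C)[C@H](O[Si](C)(C)C(C)(C)C)CC[C@H]2[C@H](O[Si](C(C)C)(C(C)C)C(C)C)C1=O
F2 | step 14 | (3R,4R,5R,7R,8R,9S,10R)-3α-[(tert-butyldimethylsilyl)oxy]-9α-[(triisopropylsilyl)oxy]eremophilane-8α,11-diol | CC(C)(O)[C@@H]1C[C@]2(C)[C@@H](C)[C@H](O[Si](C)(C)C(C)(C)C)CC[C@H]2[C@H](O[Si](C(C)C)(C(C)C)C(C)C)[C@@H]1O
F3 | step 14 | (3R,4R,5R,7R,8R,9S,10R)-3α-[(tert-butyldimethylsilyl)oxy]-8α-(1-ethoxyethoxy)-9α-[(triisopropylsilyl)oxy]eremophilan-11-ol | CC(C)(O)[C@@H]1C[C@]2(C)[C@@H](C)[C@H](O[Si](C)(C)C(C)(C)C)CC[C@H]2[C@H](O[Si](C(C)C)(C(C)C)C(C)C)[C@@H]1OC(C)OCC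
F4 | step 8 | (3R,4R,5R)-3α-[(tert-butyldimethylsilyl)oxy]-11,12,13-trinoreremophil-9-en-8-one | C1C[C@]2(C)[C@@H](C)[C@H](O[Si](C)(C)C(C)(C)C)CCC2=CC1=O
F5 | step 11 | N'-[(E)-C14-ylidene] 4-methylbenzenesulfonohydrazide of 14 (tosylhydrazone of the angular aldehyde) | C1C[C@]2(/C=N/NS(=O)(=O)c3ccc(C)cc3)[C@@H](C)[C@H](O[Si](C)(C)C(C)(C)C)CC[C@H]2C=C1O[Si](C(C)C)(C(C)C)C(C)C
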